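Remark on the chemistry: ring C has only hydrogens ortho to the C8–aryl bond, so this axis is taken as freely rotating and the target as achiral; the stereocentres of 4 and 8 are racemic and are erased downstream. The structures of the key-step precursor 6 and product 9 were checked atom by atom against the target and need no correction; 6 is kept unchanged but is used at once, without storage.

## Structural features

The target 11 is a 1,4-naphthoquinone. Its quinone ring A (C1=O, C2–OMe, C3–H, C4=O) is fused through C4a–C8a to a benzo ring B, which carries a methoxy group at C6 and, at C8, a 3,4-dimethoxyphenyl ring C joined by a single biaryl bond. There is no stereocentre, so no neighbouring stereocentres have to be related; the C8–aryl axis lies peri to the C1 carbonyl but should rotate freely. The fragile parts are the 2-methoxyquinone (a vinylogous ester that exchanges its methoxy group with nucleophiles and is easily reduced), the air-sensitive hydroquinone stages before it, and the electron-rich ring C, which does not tolerate strong one-electron oxidants. The real difficulty is regiochemical: the quinone methoxy must sit at C2, next to the carbonyl that is peri to ring C, and not at C3, and the ring B methoxy must sit at C6, meta to the hindered aryl group. The two carbonyls differ electronically: C4=O is conjugated with the C2 methoxy group through C2=C3, whereas C1=O is not. The key step exploits the fact that C4a=C8a of ring A, C8 with ring C, and C7 form a 1-arylvinylquinone diene. Only C5 and the methoxy-bearing C6 are missing, a two-carbon unit at the ketene oxidation level, and the difference between the carbonyls decides which end of the diene each carbon joins.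

## Logic of the disconnections

11 ⇒ 9 (through 10). No skeletal bond is cut. The quinone C=O groups are taken back to the O–H groups of 10, and the aromatic C6–OMe/C5=C6 unit is taken back to the C6 ketal and C5 methylene of 9 by formal return of methanol. The reason is that a ketal at C6 beside a methylene at C5 is what a cycloaddition with a ketene-level two-carbon unit leaves behind, and the hydroquinone is what such an adduct becomes on tautomerisation. The gain is that neither the aromaticity of ring B nor the quinone has to be made in the ring-forming step. The forward step must ionise the ketal and remove H5 without water, since hydrolysis would cost the C6 methyl group, and the oxidant must act on the hydroquinone only.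

9 ⇒ 6 + 7 (through 8). The bonds C4a–C5 and C6–C7 are cut. This removes C5 and C6 as one two-carbon piece and leaves all other core carbons in a single monocyclic precursor, with the C8–aryl bond, the C2 methoxy group and both quinone oxygens already in place. The gain is the loss of ring B and a convergent union of 6 with 7. The forward step must join the CH2 of 7 to C4a and not to C7, must close through carbon and not through oxygen, and needs 6 freshly made in a medium free of acid and water.

6 ⇒ 5. The C4=O bond, para to the phenolic oxygen, is cut. 6 is the reactive, short-lived member of the sequence, whereas 5 is a stable phenol. Both positions ortho to the phenol oxygen are occupied, so oxidation can only occur at the para carbon, which places the new carbonyl correctly. The forward step needs an oxidant that turns a para-unsubstituted phenol into the para-quinone without touching the 1,1-diarylethene or ring C.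

5 ⇒ 4. The C8=C7 double bond is traced back to a tertiary alcohol at C8 and a methyl group (C7). Only the methyl group has β-hydrogens, so neither regiochemistry nor alkene geometry arises. The forward dehydration must be mild enough to avoid cationic dimerisation of the electron-rich alkene.

4 ⇒ 2 + 3, and 3 ⇒ 1. The bond between C8 and the ipso carbon of ring C is cut. In 11 this is a hindered biaryl bond peri to C1=O, but in 4 it is a bond to a carbinol carbon, made by adding an aryl nucleophile to a methyl ketone, so no cross-coupling at a hindered position is needed. The gain is two commercial benzene derivatives, each with its final oxygen pattern. The forward step must tolerate the free phenol of 2, which consumes one equivalent of 3, and addition must outrun enolisation.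

## Other disconnections considered

Alternative 1: The cut is at C1–C8a and C4–C4a, removing ring A from a biaryl that already holds rings B and C.
- Forward key step: 2-bromo-3',4',5-trimethoxy-1,1'-biphenyl A1 would be dehydrobrominated with LiTMP (lithium 2,2,6,6-tetramethylpiperidide), and the strained C4a≡C8a triple bond trapped in situ by furan A2 in a [4+2] cycloaddition. The product would be 5-(3,4-dimethoxyphenyl)-7-methoxy-1,4-dihydro-1,4-epoxynaphthalene A3.
- In its favour: this cycloaddition is dependable, A2 is symmetric so the ring-forming step has no regiochemistry, the hindered C8–aryl bond is made earlier by an ordinary cross-coupling, and no unstable quinone is handled until the end.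
- Against it here: A3 brings all four carbons of ring A but only one oxygen and nothing at C2. After bridge opening and oxidation, the methoxy group would have to enter at C2 in competition with C3, so the central regiochemical problem is postponed to the last step with only the remote C6 methoxy and the peri aryl group to bias it. LiTMP must also remove the proton next to bromine and not one next to a methoxy group.
- Comparison: on structure the chosen plan is safer, because its C2 methoxy is fixed from the first starting material. On mechanism the alternative's key step is the better one, being concerted and free of orientation issues. On step economy (cross-coupling, cycloaddition, bridge opening, oxidation, methoxylation) the two are equal.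

Alternative 2: The cut is at C4a–C8a, C5–C6 and C7–C8.
- Forward key step: (S)-1-(3,4-dimethoxyphenyl)-4-methoxyocta-1,7-diyne-3,6-dione A4 and methoxyethyne A5 would be cyclotrimerised with [Rh(cod)2]BF4 and BINAP (a cationic complex of monovalent rhodium) or with Cp*RuCl(cod) (divalent ruthenium). The product would be (S)-8-(3,4-dimethoxyphenyl)-2,6-dimethoxy-2,3-dihydronaphthalene-1,4-dione A6, and one dehydrogenation would then give 11.
- In its favour: three C–C bonds and both rings form in one operation, which is better bond economy than the chosen key step. The C2 methoxy position is fixed by the tether, which is equal to the chosen plan in certainty.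
- Against it here: A4 is a double Michael acceptor with a β-methoxy ketone that can lose methanol, and its two ends must be alkynylated differently. Its stereocentre is an unnecessary burden, because the final dehydrogenation erases it and a racemate would serve. A5 is volatile, hard to store and liable to oligomerise on cationic metals. The orientation of A5 (methoxy carbon to C5 and not to C8) rests only on the difference between an aryl-substituted and an unsubstituted diyne terminus.
- Comparison: regiocontrol in the chosen plan comes from the strong, opposite polarisation of both partners, which is the more reliable basis. With an estimated four to five steps to A4, the alternative is longer overall (about seven steps against five).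

Alternative 3: The cut is at C1–C2 and C2–C3, deleting C2 and leaving a five-membered ring.
- Forward key step: 7-(3,4-dimethoxyphenyl)-5-methoxy-2,3-dihydro-1H-inden-1-one A7 would be converted to its trimethylsilyl enol ether A8. Dichlorocarbene (from CHCl3 and KOtBu, or from Cl3CCO2Na) would add to the enol double bond, and electrocyclic opening with loss of chloride would give 2-chloro-8-(3,4-dimethoxyphenyl)-6-methoxynaphthalen-1-ol A9.
- In its favour: the inserted carbon arrives with chlorine, so C2 is marked. Para-oxidation of the naphthol and addition–elimination of methoxide would place the methoxy group with no ambiguity, which is equal to or better than the chosen plan because it does not depend on an orbital bias. All intermediates are stable and storable, which is also better.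
- Against it here: A7, with its aryl group peri to the carbonyl, has to be built first (ring closure with its own regiochemistry plus a cross-coupling, about three to four steps). The carbene must add beside that peri aryl group, and two further steps follow A9.
- Comparison: the alternative builds ring A last on a preformed biaryl, so the ring B pattern must be secured separately, whereas the chosen plan sets it in the cycloaddition. At roughly eight steps against five, the chosen plan is clearly shorter.

Key step: step 4

## Route

Step 1
Reactants: 1 4-bromo-1,2-dimethoxybenzene; 2 2'-hydroxy-3'-methoxyacetophenone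
Product: 4 2-[1-(3,4-dimethoxyphenyl)-1-hydroxyethyl]-6-methoxyphenol (racemic), via (3,4-dimethoxyphenyl)magnesium bromide 3 (not isolated)
Conditions: 1 (2.5 equiv), Mg, I2 (cat.), THF, reflux; then 2, THF, 0 °C → rt; aq. NH4Cl
Reagents that add atoms: none
Why: Grignard formation followed by 1,2-addition to the ketone; the first equivalent of 3 is consumed by the phenol O–H (hence the excess of 1) and the magnesium phenoxide chelate still accepts a second equivalent at the carbonyl carbon. The new carbinol centre forms racemic and is removed in step 2.

Step 2
Reactants: 4 2-[1-(3,4-dimethoxyphenyl)-1-hydroxyethyl]-6-methoxyphenol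
Product: 5 2-[1-(3,4-dimethoxyphenyl)ethenyl]-6-methoxyphenol
Conditions: TsOH·H2O (2 mol%), toluene, 50 °C
Reagents that add atoms: none
Why: Acid-catalysed E1 dehydration through a tertiary, doubly benzylic cation stabilised by the para-methoxy group of ring C and the ortho-hydroxyl. Only the methyl group has β-hydrogens, so a single alkene without geometric isomers can form.

Step 3
Reactants: 5 2-[1-(3,4-dimethoxyphenyl)ethenyl]-6-methoxyphenol
Product: 6 2-[1-(3,4-dimethoxyphenyl)ethenyl]-6-methoxy-1,4-benzoquinone
Conditions: (KSO3)2NO (2.5 equiv), KH2PO4, H2O–acetone, 0 °C → rt; cold extraction, used at once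
Reagents that add atoms: (KSO3)2NO, dipotassium nitrosodisulfonate, [K+].[K+].[O]N(S(=O)(=O)[O-])S(=O)(=O)[O-] (supplies the C4 oxygen)
Why: Teuber oxidation: the nitroxide abstracts the phenolic hydrogen and a second equivalent couples at the para carbon, the only free position of high spin density because both ortho positions are blocked; loss of imidodisulfonate gives the para-quinone. The cold, buffered medium should leave the 1,1-diarylethene and ring C untouched.

Step 4
Reactants: 6 2-[1-(3,4-dimethoxyphenyl)ethenyl]-6-methoxy-1,4-benzoquinone; 7 1,1-dimethoxyethene
Product: 9 8-(3,4-dimethoxyphenyl)-2,6,6-trimethoxy-5,6-dihydronaphthalene-1,4-diol, via 8-(3,4-dimethoxyphenyl)-2,6,6-trimethoxy-4a,5,6,7-tetrahydronaphthalene-1,4-dione 8 (not isolated)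
Conditions: 7 (1.5 equiv), CH2Cl2, −20 °C → rt, Ar, dark
Reagents that add atoms: none
Why: The vinylquinone 6 is an electron-poor diene (C4a=C8a–C8=C7) and 7 a strongly electron-rich dienophile, so this is an inverse-electron-demand Diels–Alder cycloaddition, expected to be highly asynchronous or stepwise through a dienolate/dioxocarbenium zwitterion. The closest known reaction type is the [4+2] cycloaddition of 2-vinyl-1,4-benzoquinones with enol ethers and styrenes, of which the ketene acetal is a more nucleophilic member. Ring B closes as a six-membered carbocycle: the CH2 of 7 bonds to C4a first, and the dialkoxy carbon is then captured by the dienolate terminus C7 (6-exo-trig in the stepwise limit). The only new stereocentre, C4a of adduct 8, forms racemic and is erased when 8 enolises at C4=O and the resulting isoquinone methide shifts a hydrogen from C7 to O1, which makes ring A aromatic and leaves C7=C8 in 9. The selectivity that matters is regiochemical: the C2 methoxy group turns C4=O into a vinylogous ester, so the LUMO is centred on the O1=C1–C8a=C4a enone with its largest coefficient at the unsubstituted C4a, which directs the nucleophilic CH2 there and the oxygenated carbon to C6. Closure of the zwitterion through O1 would give an ortho ester that can reopen, whereas closure through C7 is made irreversible by aromatisation of ring A. The C2=C3 bond is an electron-rich enol ether and should not be attacked, and neutral, dry, acid-free conditions keep 7 and the ketal of 9 intact.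

Step 5
Reactants: 9 8-(3,4-dimethoxyphenyl)-2,6,6-trimethoxy-5,6-dihydronaphthalene-1,4-diol
Product: 11 8-(3,4-dimethoxyphenyl)-2,6-dimethoxynaphthalene-1,4-dione, via 8-(3,4-dimethoxyphenyl)-2,6-dimethoxynaphthalene-1,4-diol 10 (not isolated)
Conditions: TsOH (anhydrous, 5 mol%), 4 Å MS, CH2Cl2, rt, Ar; then Ag2O, MgSO4, rt
Reagents that add atoms: none
Why: Acid ionises the C6 ketal to an oxocarbenium ion and loss of H5 gives the C5=C6 enol ether, which completes the aromatic sextet of ring B, so the E1 loss of methanol is driven by aromatisation while sieves exclude water. Ag2O then dehydrogenates the electron-rich naphthalene-1,4-diol to the quinone (hydroquinone oxidation) without touching the aryl methyl ethers.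

## Compound list

1 | 4-bromo-1,2-dimethoxybenzene | COc1ccc(Br)cc1OC | starting material
2 | 2'-hydroxy-3'-methoxyacetophenone | CC(=O)c1cccc(OC)c1O | starting material
3 | (3,4-dimethoxyphenyl)magnesium bromide | COc1ccc([Mg]Br)cc1OC | intermediate (not isolated)
4 | 2-[1-(3,4-dimethoxyphenyl)-1-hydroxyethyl]-6-methoxyphenol (racemic) | COc1cccc(C(C)(O)c2ccc(OC)c(OC)c2)c1O | intermediate
5 | 2-[1-(3,4-dimethoxyphenyl)ethenyl]-6-methoxyphenol | COc1cccc(C(=C)c2ccc(OC)c(OC)c2)c1O | intermediate
6 | 2-[1-(3,4-dimethoxyphenyl)ethenyl]-6-methoxy-1,4-benzoquinone | COC1=CC(=O)C=C(C(=C)c2ccc(OC)c(OC)c2)C1=O | intermediate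
7 | 1,1-dimethoxyethene | C=C(OC)OC | starting material
8 | 8-(3,4-dimethoxyphenyl)-2,6,6-trimethoxy-4a,5,6,7-tetrahydronaphthalene-1,4-dione (racemic) | COC1=CC(=O)C2CC(OC)(OC)CC(c3ccc(OC)c(OC)c3)=C2C1=O | intermediate (not isolated)
9 | 8-(3,4-dimethoxyphenyl)-2,6,6-trimethoxy-5,6-dihydronaphthalene-1,4-diol | COc1cc(O)c2c(c1O)C(c1ccc(OC)c(OC)c1)=CC(OC)(OC)C2 | intermediate
10 | 8-(3,4-dimethoxyphenyl)-2,6-dimethoxynaphthalene-1,4-diol | COc1cc(O)c2cc(OC)cc(-c3ccc(OC)c(OC)c3)c2c1O | intermediate (not isolated)
11 | 8-(3,4-dimethoxyphenyl)-2,6-dimethoxynaphthalene-1,4-dione | COC1=CC(=O)c2cc(OC)cc(-c3ccc(OC)c(OC)c3)c2C1=O | target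

## Step count and least certain steps

Total step count: 5. Longest linear sequence: 5 steps (1 or 2 to 11); 7 joins at step 4.

Step 4 (key step). The most likely failure is collapse of the dipolar intermediate through oxygen, or its protonation without ring closure, because the dienolate is ambident and ketene acetals can add to quinones in this way. Further concerns are bonding of the CH2 of 7 at the vinyl terminus C7 (reversed orientation), redox exchange between the product hydroquinone and unreacted 6, and addition of the new phenolic O–H groups to excess 7. The fallback is a normal-demand Diels–Alder construction of ring B on the free double bond of a methoxyquinone. It sets out from 1 and comes back at 11.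
- Heck coupling of 1 with but-3-en-2-one (Pd(OAc)2, P(o-tol)3, Et3N, MeCN, 90 °C) should give (E)-4-(3,4-dimethoxyphenyl)but-3-en-2-one F1.
- Silylation (TMSOTf, Et3N, Et2O, 0 °C) should give (E)-{[4-(3,4-dimethoxyphenyl)buta-1,3-dien-2-yl]oxy}trimethylsilane F2.
- F2 and commercial 2-methoxy-1,4-benzoquinone (toluene, rt to 60 °C) should give the cis-fused endo adduct 8-(3,4-dimethoxyphenyl)-2-methoxy-6-(trimethylsilyloxy)-4a,5,8,8a-tetrahydronaphthalene-1,4-dione F3. The same carbonyl bias applies: the nucleophilic CH2 terminus of the diene should bond to the carbon β to the carbonyl that is not a vinylogous ester, and the aryl-bearing terminus to the carbon next to it.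
- Desilylation and dehydrogenation (dilute HCl in THF, then DDQ in dioxane) should give 8-(3,4-dimethoxyphenyl)-6-hydroxy-2-methoxynaphthalene-1,4-dione F4.
- O-methylation (MeI, K2CO3, acetone) should then give 11.

Step 3. The most likely failure is self-Diels–Alder dimerisation of the vinylquinone (its diene with the quinone double bond of a second molecule) during concentration or chromatography. The fallback stores the material at the hydroquinone level and releases the quinone only in dilute, dry solution. It sets out from 5 and comes back at 6. The cold organic extract of the oxidation is shaken at once with aqueous Na2S2O4, which should give 2-[1-(3,4-dimethoxyphenyl)ethenyl]-6-methoxybenzene-1,4-diol F5. F5 is then oxidised with Ag2O and MgSO4 in dry CH2Cl2, and the filtered solution of 6 is run directly into cold 7 for step 4.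

Step 5. The most likely failure is hydrolysis of the ketal by traces of water, which would end in loss of the C6 methyl group. Acid-promoted side reactions of the naphthalenediol, such as etherification by the liberated methanol, are a second risk. The fallback reverses the order and avoids acid. It sets out from 9 and comes back at 11. Oxidation of 9 (Ag2O, MgSO4, CH2Cl2) should give 8-(3,4-dimethoxyphenyl)-2,6,6-trimethoxy-5,6-dihydronaphthalene-1,4-dione F6. Et3N or DBU should then remove the vinylogously acidic H5 (γ to C1=O) and expel methoxide from C6 in an E1cB elimination that aromatises ring B and gives 11 directly.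

Step 1. The most likely failure is enolisation of the methyl ketone by the basic aryl Grignard reagent, together with slow addition to the electron-rich magnesium phenoxide chelate, so that 2 is returned. The fallback masks the phenol. It sets out from 2 and comes back at 5. Protection (MOMCl, iPr2NEt, CH2Cl2) should give 1-[3-methoxy-2-(methoxymethoxy)phenyl]ethan-1-one F7. Addition of 3 (1.3 equiv, THF, 0 °C) should give 1-(3,4-dimethoxyphenyl)-1-[3-methoxy-2-(methoxymethoxy)phenyl]ethan-1-ol F8. TsOH in MeOH at 50 °C should then remove the acetal and dehydrate the carbinol in one operation to give 5.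

## Further compounds

F1 | step 4 | (E)-4-(3,4-dimethoxyphenyl)but-3-en-2-one | CC(=O)/C=C/c1ccc(OC)c(OC)c1
F2 | step 4 | (E)-{[4-(3,4-dimethoxyphenyl)buta-1,3-dien-2-yl]oxy}trimethylsilane | C=C(O[Si](C)(C)C)/C=C/c1ccc(OC)c(OC)c1
F3 | step 4 | 8-(3,4-dimethoxyphenyl)-2-methoxy-6-(trimethylsilyloxy)-4a,5,8,8a-tetrahydronaphthalene-1,4-dione (racemic, H4a, H8 and H8a cis, one enantiomer drawn) | COC1=CC(=O)[C@@H]2CC(O[Si](C)(C)C)=C[C@H](c3ccc(OC)c(OC)c3)[C@@H]2C1=O
F4 | step 4 | 8-(3,4-dimethoxyphenyl)-6-hydroxy-2-methoxynaphthalene-1,4-dione | COC1=CC(=O)c2cc(O)cc(-c3ccc(OC)c(OC)c3)c2C1=O
F5 | step 3 | 2-[1-(3,4-dimethoxyphenyl)ethenyl]-6-methoxybenzene-1,4-diol | COc1cc(O)cc(C(=C)c2ccc(OC)c(OC)c2)c1O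
F6 | step 5 | 8-(3,4-dimethoxyphenyl)-2,6,6-trimethoxy-5,6-dihydronaphthalene-1,4-dione | COC1=CC(=O)C2=C(C1=O)C(c1ccc(OC)c(OC)c1)=CC(OC)(OC)C2
F7 | step 1 | 1-[3-methoxy-2-(methoxymethoxy)phenyl]ethan-1-one | CC(=O)c1cccc(OC)c1OCOC
F8 | step 1 | 1-(3,4-dimethoxyphenyl)-1-[3-methoxy-2-(methoxymethoxy)phenyl]ethan-1-ol (racemic) | COCOc1c(OC)cccc1C(C)(O)c1ccc(OC)c(OC)c1
A1 | alternative 1 | 2-bromo-3',4',5-trimethoxy-1,1'-biphenyl | COc1ccc(Br)c(c1)-c1ccc(OC)c(OC)c1
A2 | alternative 1 | furan | c1ccoc1
A3 | alternative 1 | 5-(3,4-dimethoxyphenyl)-7-methoxy-1,4-dihydro-1,4-epoxynaphthalene (racemic, one enantiomer drawn) | COc1cc(-c2ccc(OC)c(OC)c2)c2c(c1)[C@@H]1C=C[C@H]2O1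
A4 | alternative 2 | (S)-1-(3,4-dimethoxyphenyl)-4-methoxyocta-1,7-diyne-3,6-dione | CO[C@H](C(=O)C#Cc1ccc(OC)c(OC)c1)CC(=O)C#C
A5 | alternative 2 | methoxyethyne | COC#C
A6 | alternative 2 | (S)-8-(3,4-dimethoxyphenyl)-2,6-dimethoxy-2,3-dihydronaphthalene-1,4-dione | CO[C@H]1CC(=O)c2cc(OC)cc(-c3ccc(OC)c(OC)c3)c2C1=O
A7 | alternative 3 | 7-(3,4-dimethoxyphenyl)-5-methoxy-2,3-dihydro-1H-inden-1-one | COc1cc2c(c(c1)-c1ccc(OC)c(OC)c1)C(=O)CC2
A8 | alternative 3 | {[4-(3,4-dimethoxyphenyl)-6-methoxy-1H-inden-3-yl]oxy}trimethylsilane | COc1cc2c(c(c1)-c1ccc(OC)c(OC)c1)C(O[Si](C)(C)C)=CC2
A9 | alternative 3 | 2-chloro-8-(3,4-dimethoxyphenyl)-6-methoxynaphthalen-1-ol | Oc1c(Cl)ccc2cc(OC)cc(-c3ccc(OC)c(OC)c3)c12
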